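**Retrosynthetic overview**

1. C12=C13 is cut by cross-metathesis: an allyl-decalin diol plus (S)-tulipalin B acetate, which brings C14 and the acetate; the lactone ring is attached last.
2. Ring A functionality (C3–OH, C4 with CH3/CH2OH, trans C5–H) comes from a bicyclic cross-conjugated dienone β-keto ester by Birch reductive C-methylation, enone reduction and LiAlH4.
3. Key step: enantioselective oxidative dearomatization of a tetrasubstituted salicylate. A tethered (Z)-allylsilane attacks the methyl-bearing para carbon, closing ring B and setting C10 (quaternary), C9 and the exocyclic methylene at once.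
4. The phenol comes from lateral alkylation of methyl 6-hydroxy-2,3-dimethylbenzoate (from 2,3-dimethylbenzoic acid) with an allylic chloride built from propargyl alcohol and allyl bromide.
5. Ring order: ring A (the benzene ring of the feedstock), then ring B (dearomatizing cyclization), then the butenolide (chiral pool, appended by metathesis).

Assumption 1: locants C1–C20 in the explanations follow labdane numbering of the target (C4 bears CH3/CH2OH, C10 the angular methyl, C9 the side chain, C8 the methylidene, C14 the acetate).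

Assumption 2: "ArI*(OAc)2" is the pre-formed bis(acetoxy)-λ3-iodane of commercial C2-symmetric 2,2′-[(2-iodo-1,3-phenylene)bis(oxy)]bis[N-(2,4,6-trimethylphenyl)propanamide] (made with NaBO3·4H2O/AcOH; reagent preparation, not counted as a step). The reagent enantiomer that furnishes the (4aS,5R) dienone is the one used.

**Step 1**
Reactants: 1 2,3-dimethylbenzoic acid
Product: 2 6-hydroxy-2,3-dimethylbenzoic acid
Conditions: Pd(OAc)2 (10 mol%), KOAc, 1,4-benzoquinone (additive), O2 (1 atm), DMA, 115 °C
Reagents that add atoms: dioxygen, O=O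
Why: Carboxylate-directed ortho C–H palladation and oxygenation (Pd-catalysed C–H hydroxylation of benzoic acids) can only occur at C6, the single free ortho position.

**Step 2**
Reactants: 2 6-hydroxy-2,3-dimethylbenzoic acid
Product: 3 methyl 6-hydroxy-2,3-dimethylbenzoate
Conditions: MeI, KHCO3, DMF, 25 °C
Reagents that add atoms: iodomethane, CI
Why: SN2 O-alkylation of the carboxylate; bicarbonate does not deprotonate the hydrogen-bonded phenol, so only the ester forms.

**Step 3**
Reactants: 4 prop-2-yn-1-ol; 5 3-bromoprop-1-ene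
Product: 6 (2Z)-2-bromohexa-2,5-dien-1-ol
Conditions: PdBr2(PhCN)2 (3 mol%), excess 5, THF, 20 °C
Reagents that add atoms: none
Why: Haloallylation of a terminal alkyne by divalent palladium (cis-bromopalladation with Br at the internal carbon, insertion of allyl bromide, β-bromide elimination) gives the 1-bromo-1,4-diene with Br and allyl cis.

**Step 4**
Reactants: 6 (2Z)-2-bromohexa-2,5-dien-1-ol
Product: 7 (2Z)-2-[(trimethylsilyl)methyl]hexa-2,5-dien-1-ol
Conditions: Me3SiCH2MgCl (2.5 equiv), Pd(PPh3)4 (5 mol%), THF, 0 to 50 °C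
Reagents that add atoms: (trimethylsilylmethyl)magnesium chloride, C[Si](C)(C)C[Mg]Cl
Why: Kumada–Corriu coupling of the alkenyl bromide proceeds with retention of geometry (the first equivalent of Grignard reagent only deprotonates the alcohol), so CH2SiMe3 ends cis to the allyl group.

**Step 5**
Reactants: 7 (2Z)-2-[(trimethylsilyl)methyl]hexa-2,5-dien-1-ol
Product: 8 [(2E)-2-(chloromethyl)hexa-2,5-dien-1-yl](trimethyl)silane
Conditions: N-chlorosuccinimide, Me2S, CH2Cl2, −20 to 0 °C
Reagents that add atoms: N-chlorosuccinimide, O=C1CCC(=O)N1Cl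
Why: Corey–Kim chlorination via the alkoxysulfonium salt gives the primary allylic chloride by SN2 under neutral conditions, without allylic transposition, alkene isomerization or protodesilylation.

**Step 6**
Reactants: 3 methyl 6-hydroxy-2,3-dimethylbenzoate; 8 [(2E)-2-(chloromethyl)hexa-2,5-dien-1-yl](trimethyl)silane
Product: 10 methyl 6-hydroxy-3-methyl-2-{(3Z)-3-[(trimethylsilyl)methyl]hepta-3,6-dien-1-yl}benzoate, via dilithiated salicylate 9 (not isolated)
Conditions: LiN(i-Pr)2 (2.2 equiv), THF, −78 °C; then 8, −78 to 0 °C; H2O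
Reagents that add atoms: none
Why: Lateral (benzylic) lithiation of the o-toluate dianion occurs only at the methyl ortho to the ester, and the carbanion displaces the primary allylic chloride by SN2, leaving the alkene geometry intact.

**Step 7**
Reactants: 10 methyl 6-hydroxy-3-methyl-2-{(3Z)-3-[(trimethylsilyl)methyl]hepta-3,6-dien-1-yl}benzoate
Product: 11 methyl (4aS,5R)-4a-methyl-6-methylidene-2-oxo-5-(prop-2-en-1-yl)-2,4a,5,6,7,8-hexahydronaphthalene-1-carboxylate
Conditions: ArI*(OAc)2 (1.1 equiv), CH2Cl2/(CF3)2CHOH 4:1, −40 °C; aq NaHCO3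
Reagents that add atoms: none
Why: Proposed new method: the phenol exchanges onto the chiral trivalent-iodine reagent to give an O-bound aryloxy-λ3-iodane whose ring faces are differentiated by the C2-symmetric lactamide arms; the ester deactivates and blocks the ortho carbon, so the tethered allylsilane attacks the methyl-bearing para carbon through a chair-like six-membered transition state in which the allyl group (cis to CH2SiMe3) is pseudo-equatorial and H is anti to the methyl, the β-silyl cation then loses silicon to give the exocyclic methylene, and loss of ArI* delivers the dienone with C10 and C9 set together; the closest known reaction types are the PhI(OAc)2/(CF3)2CHOH "aromatic ring umpolung" trapping of phenols by allylsilanes (oxidative Hosomi–Sakurai cyclization) and chiral aryl-iodide-mediated enantioselective phenol dearomatization (Kita–Ishihara type); a stoichiometric pre-formed iodane is used because peracid co-oxidants would epoxidize the allylsilane.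

**Step 8**
Reactants: 11 methyl (4aS,5R)-4a-methyl-6-methylidene-2-oxo-5-(prop-2-en-1-yl)-2,4a,5,6,7,8-hexahydronaphthalene-1-carboxylate
Product: 13 methyl (1S,4aS,5R,8aS)-1,4a-dimethyl-6-methylidene-2-oxo-5-(prop-2-en-1-yl)-1,2,4a,5,6,7,8,8a-octahydronaphthalene-1-carboxylate, via lithium enolate 12 (not isolated)
Conditions: Li (2.2 equiv), NH3(l)/THF, t-BuOH (1.0 equiv), −78 °C; then MeI, −78 to −33 °C
Reagents that add atoms: iodomethane, CI
Why: Birch-type reductive alkylation (Stork): the two electrons enter the doubly activated alkylidene β-keto ester, protonation at C5 gives the trans ring fusion, and the β-keto ester enolate (inert to further reduction) is C-methylated from the face opposite the axial angular methyl, leaving CO2Me axial and CH3 equatorial at C4.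

**Step 9**
Reactants: 13 methyl (1S,4aS,5R,8aS)-1,4a-dimethyl-6-methylidene-2-oxo-5-(prop-2-en-1-yl)-1,2,4a,5,6,7,8,8a-octahydronaphthalene-1-carboxylate
Product: 14 methyl (1S,4aS,5R,8aS)-1,4a-dimethyl-6-methylidene-2-oxo-5-(prop-2-en-1-yl)decahydronaphthalene-1-carboxylate
Conditions: K[BH(sec-Bu)3] (1.1 equiv), THF, −78 °C; H2O
Reagents that add atoms: none
Why: Conjugate (1,4) hydride reduction of the β-unsubstituted cyclohexenone by the bulky trialkylborohydride; the carbonyl is shielded by the adjacent quaternary carbon, the ester and isolated alkenes are untouched, and no stereocentre is created.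

**Step 10**
Reactants: 14 methyl (1S,4aS,5R,8aS)-1,4a-dimethyl-6-methylidene-2-oxo-5-(prop-2-en-1-yl)decahydronaphthalene-1-carboxylate
Product: 15 (1R,2R,4aS,5R,8aS)-1-(hydroxymethyl)-1,4a-dimethyl-6-methylidene-5-(prop-2-en-1-yl)decahydronaphthalen-2-ol
Conditions: LiAlH4, THF, 0 to 40 °C; aqueous work-up
Reagents that add atoms: none
Why: Hydride reduction of ketone and ester: the small hydride attacks the C3 ketone axially (the equatorial trajectory is blocked by the axial C4 substituent) to give the equatorial alcohol, and the axial ester becomes the CH2OH.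

**Step 11**
Reactants: 16 (4S)-4-hydroxyoxolan-2-one
Product: 18 (3S,4S)-3-[(dimethylamino)methyl]-4-hydroxyoxolan-2-one, via dilithium enolate alkoxide 17 (not isolated)
Conditions: LiN(i-Pr)2 (2.2 equiv), THF, −78 °C; then CH2=NMe2 iodide, −78 to −20 °C; H2O
Reagents that add atoms: N,N-dimethylmethaniminium iodide (Eschenmoser's salt), C=[N+](C)C.[I-]
Why: Mannich reaction of the lactone enolate–alkoxide dianion with Eschenmoser's salt; the alkoxide cannot be eliminated, the carbinol centre is untouched, and the new trans α-centre is destroyed in the next step.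

**Step 12**
Reactants: 18 (3S,4S)-3-[(dimethylamino)methyl]-4-hydroxyoxolan-2-one
Product: 20 (4S)-4-hydroxy-3-methylideneoxolan-2-one, via trimethylammonium iodide 19 (not isolated)
Conditions: MeI, MeOH, 25 °C; then NaHCO3, CH2Cl2/H2O, 25 °C
Reagents that add atoms: none
Why: N-quaternization then E1cB (Hofmann-type) loss of trimethylamine is the classical α-methylenation of lactones; the free β-hydroxyl is a poor leaving group, so the carbinol centre is retained.

**Step 13**
Reactants: 20 (4S)-4-hydroxy-3-methylideneoxolan-2-one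
Product: 21 (3S)-4-methylidene-5-oxooxolan-3-yl acetate
Conditions: Ac2O, pyridine, DMAP (cat.), CH2Cl2, 0 °C
Reagents that add atoms: acetic anhydride, CC(=O)OC(C)=O
Why: DMAP-catalysed O-acylation of the secondary alcohol; no stereocentre is touched.

**Step 14**
Reactants: 15 (1R,2R,4aS,5R,8aS)-1-(hydroxymethyl)-1,4a-dimethyl-6-methylidene-5-(prop-2-en-1-yl)decahydronaphthalen-2-ol; 21 (3S)-4-methylidene-5-oxooxolan-3-yl acetate
Product: 22 (3S,4E)-4-{2-[(1R,4aS,5R,6R,8aS)-6-hydroxy-5-(hydroxymethyl)-5,8a-dimethyl-2-methylidenedecahydronaphthalen-1-yl]ethylidene}-5-oxooxolan-3-yl acetate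
Conditions: second-generation Hoveyda–Grubbs catalyst RuCl2(H2IMes)(=CH–C6H4-2-O-i-Pr) (10 mol%), 2,6-dichloro-1,4-benzoquinone (20 mol%), 21 (3 equiv), CH2Cl2, 40 °C
Reagents that add atoms: none
Why: Olefin cross-metathesis between the monosubstituted allyl alkene and the 1,1-disubstituted α-methylene lactone (which does not homodimerize), the hindered exocyclic methylene being unreactive; the E alkylidene lactone is expected as the thermodynamically preferred isomer, and the acetate arrives in place so the 3- and 19-hydroxyls need no protection.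

**Compound list**

1 | 2,3-dimethylbenzoic acid | Cc1cccc(C(=O)O)c1C | starting material
2 | 6-hydroxy-2,3-dimethylbenzoic acid | Cc1ccc(O)c(C(=O)O)c1C | intermediate
3 | methyl 6-hydroxy-2,3-dimethylbenzoate | COC(=O)c1c(O)ccc(C)c1C | intermediate
4 | prop-2-yn-1-ol (propargyl alcohol) | C#CCO | starting material
5 | 3-bromoprop-1-ene (allyl bromide) | C=CCBr | starting material
6 | (2Z)-2-bromohexa-2,5-dien-1-ol (Br cis to allyl) | OC/C(Br)=C/CC=C | intermediate
7 | (2Z)-2-[(trimethylsilyl)methyl]hexa-2,5-dien-1-ol (CH2SiMe3 cis to allyl) | OC/C(C[Si](C)(C)C)=C/CC=C | intermediate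
8 | [(2E)-2-(chloromethyl)hexa-2,5-dien-1-yl](trimethyl)silane (CH2SiMe3 cis to allyl) | ClC/C(C[Si](C)(C)C)=C/CC=C | intermediate
9 | dilithium salt of 3 (phenoxide and benzylic carbanion at the 2-methyl) | [Li+].[Li+].COC(=O)c1c([O-])ccc(C)c1[CH2-] | intermediate
10 | methyl 6-hydroxy-3-methyl-2-{(3Z)-3-[(trimethylsilyl)methyl]hepta-3,6-dien-1-yl}benzoate | COC(=O)c1c(O)ccc(C)c1CC/C(C[Si](C)(C)C)=C/CC=C | intermediate
11 | methyl (4aS,5R)-4a-methyl-6-methylidene-2-oxo-5-(prop-2-en-1-yl)-2,4a,5,6,7,8-hexahydronaphthalene-1-carboxylate | C=C1CCC2=C(C(=O)OC)C(=O)C=C[C@@]2(C)[C@@H]1CC=C | intermediate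
12 | lithium enolate of the C5-reduced β-keto ester (trans ring fusion, C1=C2 retained) | [Li+].C=C1CC[C@@H]2C(C(=O)OC)=C([O-])C=C[C@@]2(C)[C@@H]1CC=C | intermediate
13 | methyl (1S,4aS,5R,8aS)-1,4a-dimethyl-6-methylidene-2-oxo-5-(prop-2-en-1-yl)-1,2,4a,5,6,7,8,8a-octahydronaphthalene-1-carboxylate | C=C1CC[C@@H]2[C@](C)(C(=O)OC)C(=O)C=C[C@@]2(C)[C@@H]1CC=C | intermediate
14 | methyl (1S,4aS,5R,8aS)-1,4a-dimethyl-6-methylidene-2-oxo-5-(prop-2-en-1-yl)decahydronaphthalene-1-carboxylate | C=C1CC[C@@H]2[C@](C)(C(=O)OC)C(=O)CC[C@@]2(C)[C@@H]1CC=C | intermediate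
15 | (1R,2R,4aS,5R,8aS)-1-(hydroxymethyl)-1,4a-dimethyl-6-methylidene-5-(prop-2-en-1-yl)decahydronaphthalen-2-ol | C=C1CC[C@@H]2[C@](C)(CO)[C@H](O)CC[C@@]2(C)[C@@H]1CC=C | intermediate
16 | (4S)-4-hydroxyoxolan-2-one [(S)-3-hydroxy-γ-butyrolactone] | O=C1OC[C@@H](O)C1 | starting material
17 | dilithium enolate alkoxide of 16 | [Li+].[Li+].[O-]C1=C[C@H]([O-])CO1 | intermediate
18 | (3S,4S)-3-[(dimethylamino)methyl]-4-hydroxyoxolan-2-one (trans) | CN(C)C[C@@H]1C(=O)OC[C@H]1O | intermediate
19 | {[(3S,4S)-4-hydroxy-2-oxooxolan-3-yl]methyl}trimethylammonium iodide | C[N+](C)(C)C[C@@H]1C(=O)OC[C@H]1O.[I-] | intermediate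
20 | (4S)-4-hydroxy-3-methylideneoxolan-2-one [(S)-tulipalin B] | C=C1C(=O)OC[C@H]1O | intermediate
21 | (3S)-4-methylidene-5-oxooxolan-3-yl acetate | C=C1C(=O)OC[C@H]1OC(C)=O | intermediate
22 | (3S,4E)-4-{2-[(1R,4aS,5R,6R,8aS)-6-hydroxy-5-(hydroxymethyl)-5,8a-dimethyl-2-methylidenedecahydronaphthalen-1-yl]ethylidene}-5-oxooxolan-3-yl acetate (14-O-acetylandrographolide, CNP0077248.1) | C=C1CC[C@@H]2[C@](C)(CO)[C@H](O)CC[C@@]2(C)[C@@H]1C/C=C1/C(=O)OC[C@H]1OC(C)=O | target

**Step count**

Total: 14 steps. Longest linear sequence: 9 steps (3, 4, 5, 6, 7, 8, 9, 10, 14, from propargyl alcohol and allyl bromide). The arene branch (1, 2, 6–10, 14) is 8 steps and the lactone branch (11–14) is 4.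

**Three steps most likely to fail**

Step 7 (key dearomatizing cyclization; enantio-induction at the para carbon is unproven, and the ester-deactivated phenol may oxidize slowly). Fallback, from 10 back to 11: asymmetric induction is given up. 10 is cyclized with achiral PhI(OAc)2 in (CF3)2CHOH/CH2Cl2 at −20 °C, the established racemic conditions for allylsilane trapping of oxidized phenols. This gives 11 together with its enantiomer methyl (4aR,5S)-4a-methyl-6-methylidene-2-oxo-5-(prop-2-en-1-yl)-2,4a,5,6,7,8-hexahydronaphthalene-1-carboxylate F1. The racemate is resolved by preparative supercritical-fluid chromatography on a cellulose-carbamate chiral phase, and 11 continues into step 8.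

Step 8 (the dissolving metal must choose the doubly activated alkene over the simple enone, and the enolate must be C-methylated in ammonia). Fallback, from 11 back to 14: the order of the two reductions is reversed so that the reductive methylation runs on a classical octalone β-keto ester. K[BH(sec-Bu)3] in THF at −78 °C adds hydride to the unhindered β-CH of the disubstituted enone (the fully substituted β-carbon of the other enone is inaccessible), giving methyl (4aS,5R)-4a-methyl-6-methylidene-2-oxo-5-(prop-2-en-1-yl)-2,3,4,4a,5,6,7,8-octahydronaphthalene-1-carboxylate F2. Li/NH3 with t-BuOH (1 equiv) then gives the trans-fused lithium enolate F3, which is methylated in the same flask with MeI to give 14 directly; step 9 is no longer needed.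

Step 14 (cross-metathesis onto a 1,1-disubstituted, β-branched lactone; reactivity and E/Z are the risks). Fallback, from 15 back to 22: the lactone is closed after the metathesis instead of before. (tert-Butyldimethylsilyloxy)acetaldehyde and 1,1,1,3,3,3-hexafluoropropan-2-yl acrylate are joined by a β-isocupreidine-catalysed asymmetric Morita–Baylis–Hillman reaction to give 1,1,1,3,3,3-hexafluoropropan-2-yl (3S)-4-{[tert-butyl(dimethyl)silyl]oxy}-3-hydroxy-2-methylidenebutanoate F4 (the pseudo-enantiomeric catalyst is used if the sense of induction is reversed for this aldehyde). Ac2O/pyridine gives 1,1,1,3,3,3-hexafluoropropan-2-yl (3S)-3-(acetyloxy)-4-{[tert-butyl(dimethyl)silyl]oxy}-2-methylidenebutanoate F5. Cross-metathesis of 15 with this open-chain methacrylate-type partner (second-generation Hoveyda–Grubbs catalyst, CH2Cl2, 40 °C) gives 1,1,1,3,3,3-hexafluoropropan-2-yl (2E)-2-[(1S)-1-(acetyloxy)-2-{[tert-butyl(dimethyl)silyl]oxy}ethyl]-4-[(1R,4aS,5R,6R,8aS)-6-hydroxy-5-(hydroxymethyl)-5,8a-dimethyl-2-methylidenedecahydronaphthalen-1-yl]but-2-enoate F6. HF·pyridine in MeCN removes the silyl group under acidic conditions (to avoid acetyl migration), and the freed primary alcohol closes onto the activated ester to give 22.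

**Further compounds**

F1 | step 7 | methyl (4aR,5S)-4a-methyl-6-methylidene-2-oxo-5-(prop-2-en-1-yl)-2,4a,5,6,7,8-hexahydronaphthalene-1-carboxylate (enantiomer of 11) | C=C1CCC2=C(C(=O)OC)C(=O)C=C[C@]2(C)[C@H]1CC=C
F2 | step 8 | methyl (4aS,5R)-4a-methyl-6-methylidene-2-oxo-5-(prop-2-en-1-yl)-2,3,4,4a,5,6,7,8-octahydronaphthalene-1-carboxylate | C=C1CCC2=C(C(=O)OC)C(=O)CC[C@@]2(C)[C@@H]1CC=C
F3 | step 8 | lithium enolate of the trans-fused saturated β-keto ester (from F2 by two-electron reduction) | [Li+].C=C1CC[C@@H]2C(C(=O)OC)=C([O-])CC[C@@]2(C)[C@@H]1CC=C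
F4 | step 14 | 1,1,1,3,3,3-hexafluoropropan-2-yl (3S)-4-{[tert-butyl(dimethyl)silyl]oxy}-3-hydroxy-2-methylidenebutanoate | C=C(C(=O)OC(C(F)(F)F)C(F)(F)F)[C@H](O)CO[Si](C)(C)C(C)(C)C
F5 | step 14 | 1,1,1,3,3,3-hexafluoropropan-2-yl (3S)-3-(acetyloxy)-4-{[tert-butyl(dimethyl)silyl]oxy}-2-methylidenebutanoate | C=C(C(=O)OC(C(F)(F)F)C(F)(F)F)[C@H](OC(C)=O)CO[Si](C)(C)C(C)(C)C
F6 | step 14 | 1,1,1,3,3,3-hexafluoropropan-2-yl (2E)-2-[(1S)-1-(acetyloxy)-2-{[tert-butyl(dimethyl)silyl]oxy}ethyl]-4-[(1R,4aS,5R,6R,8aS)-6-hydroxy-5-(hydroxymethyl)-5,8a-dimethyl-2-methylidenedecahydronaphthalen-1-yl]but-2-enoate | C=C1CC[C@@H]2[C@](C)(CO)[C@H](O)CC[C@@]2(C)[C@@H]1C/C=C(/C(=O)OC(C(F)(F)F)C(F)(F)F)[C@H](OC(C)=O)CO[Si](C)(C)C(C)(C)C
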